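Late times opened the meeting on this flask. The first chemist wrote the tail of the amber run on the board, substrate at 42% after 4.00 d and 37% after 10.0 d, and argued that a run which has nearly stopped shows how far a charge of reagent goes.

the same everywhere: reagent in the second phase 0.0126 M
- red: substrate 0.0060 M; run made earlier
- amber: substrate 0.0090 M; run made earlier
- flask: substrate 0.012 M; time 10 d; volume of the second phase over the first 0.50

- red (time / d: target / %, substrate / %): 2.50: 15, 42; 5.00: 12, 32; 8.00: 10, 23; 10.0: 8, 18
- amber (time / d: target / %, substrate / %): 0.833: 19, 72; 1.67: 21, 54; 4.00: 12, 42; 10.0: 9, 37

(standard deviation of a reading: 2 percentage points)

- in the second phase: reagent in the second phase; everything else is in the first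
- charges count per volume of the first phase; a concentration in a rate is the amount of a species over the volume of its own phase; every rate counts per litre of the first phase
- the numbers in the tables scatter by 2 percentage points (one standard deviation)
- the earlier runs hold the two phases in the same ratio of volumes as the flask asked about

- amount of target at 10 d, in percent of the substrate charged
- part of the substrate charged that has reacted at 10 d

She reckoned that amber's c_substrate had dropped by 0.00567 M, so with c_reagent in the second phase at 0.0126 M the run's price read 2.22. The price, she said, is the reagent charged per substrate reacted once a run stalls.

The second chemist objected that red gives no price, since its substrate was still falling, from 23% at 8.00 d to 18% at 10.0 d. That left one reading, with its scatter of 2 percentage points.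

The first chemist then froze the price, treating the reagent as the limiting reagent, and reckoned for the flask, with c_substrate at 0.012 M and the same reagent charge, 47.2% reacted by 10 d.

The forecaster argued that “the reagent is used up at roughly two equivalents per substrate reacted” and put the reacted part at 49%, a little above the first chemist's figure, and target at 10%.

The flask gives 59.7% reacted and target at 9.48%.

    reagent in the reaction phase ⇌ reagent in the second phase, rate k1*([reagent in the reaction phase] - [reagent in the second phase]/K1) per volume of the first phase (partition coefficient = 1.70, kL = 0.0410 h⁻¹)
    substrate + reagent in the reaction phase → target (k = 11.0 M⁻¹ h⁻¹)
    reagent in the reaction phase + target → over-reacted product (k = 24.0 M⁻¹ h⁻¹)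
    reagent in the reaction phase ⇌ dormant form (K = 13.0, k = 0.0750 h⁻¹)
    target ⇌ isomer of the product (K = 3.00, k = 0.0210 h⁻¹)

In the flask, substrate and reagent in the reaction phase made target mainly early, with 89% of that step's turnover up to 10 d done by 5.00 d, while reagent in the second phase fell to 1.73% of its charge and over-reacted product and isomer of the product grew to 21.4% and 21.6%. At 10.0 d, with 0.644% of that charge still in the second phase and 0.00232 M of dormant form, the flask's reagent charged per substrate reacted, reckoned like the price but at that time, stood at 1.76, below the 2.22 read from amber, and the same ratio for the neighbour charged with 0.048 M of substrate, 21.7% reacted, stood at 1.21.

The numbers in the tables come from a simulation for an exercise; scatter was added.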